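Ring A is the central benzene: C1 bears the methide carbon, C2 a 4-hydroxyphenyl, C3 and C4 are CH, C5 bears CH2OH and C6 the arylethynyl group. Going backwards, the quinone methide becomes the triarylmethane C–H, CH2OH becomes CO2Me, the four phenols become silyl ethers, and ring A is cut at C1–C6 and C2–C3.
Enabling feature: C3–C6 of ring A, with the C5 carbon substituent next to the C6 alkyne, are positions 3–6 of a 2-pyrone with an ester at position 5 and the arylethynyl group at position 6. C1 and C2 are the two sp carbons of a 1,1,3-triarylpropyne.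
Forward: the silylated aryl iodide feeds both halves. Half (a) runs arylalkyne → propiolic acid → alkynyl β-keto ester → pyrone. Half (b) runs aryl Grignard reagent plus silylated 4-hydroxybenzaldehyde → benzhydrol → triarylpropyne.
The halves are joined by an inverse-demand Diels–Alder reaction with loss of CO2, which closes ring A, the only ring made in the route. Ester reduction, desilylation and dehydrogenation to the quinone methide follow.
Stereochemistry: the target has no stereocentre and no configured double bond (the methide carbon carries a symmetric cyclohexadienone), and the bridgehead centres of the cycloadduct vanish with CO2.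

Key step: step 9

Remark on the chemistry: the four phenols are carried as triisopropylsilyl ethers. A fourfold aryl methyl ether cleavage with BBr3 or hot thiolate next to a 2-alkynylbenzoate or 2-alkynylbenzyl alcohol invites addition across the alkyne, whereas buffered fluoride should touch neither.
Abbreviation: Ar = 4-[(triisopropylsilyl)oxy]phenyl.

Step 1
Reactants: 1 4-iodophenol
Product: 2 (4-iodophenoxy)triisopropylsilane (Ar–I)
Conditions: i-Pr3SiCl, imidazole, DMF, rt
Reagents that add atoms: triisopropylsilyl chloride, CC(C)[Si](Cl)(C(C)C)C(C)C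
Why: Imidazole-promoted O-silylation of a phenol is fast and clean, and the bulky silyl ether should resist organometallics, catalytic carbonate in methanol, amine bases and 180 °C yet fall to fluoride.

Step 2
Reactants: 2 (4-iodophenoxy)triisopropylsilane; 3 ethynyltrimethylsilane
Product: 5 (4-ethynylphenoxy)triisopropylsilane (Ar–C≡CH), via silylalkyne 4 (not isolated)
Conditions: PdCl2(PPh3)2 (2 mol %), CuI (4 mol %), Et3N, THF, rt; filter, concentrate; then K2CO3 (0.2 equiv), MeOH–THF, 0 °C to rt
Reagents that add atoms: none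
Why: Sonogashira coupling of the aryl iodide followed by carbonate-catalysed methanolysis of the C–SiMe3 bond should give the terminal alkyne, the hindered aryl O–Si bond being inert to catalytic methoxide.

Step 3
Reactants: 5 (4-ethynylphenoxy)triisopropylsilane
Product: 7 3-Ar-prop-2-ynoic acid (Ar–C≡C–CO2H), via lithium acetylide 6 (not isolated)
Conditions: n-BuLi, THF, −78 °C; CO2 (gas), −78 °C to 0 °C; cold 1 M HCl
Reagents that add atoms: carbon dioxide, O=C=O
Why: Carboxylation of a lithium acetylide is the standard route to arylpropiolic acids, and the aryl silyl ether tolerates n-BuLi at −78 °C.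

Step 4
Reactants: 7 3-Ar-prop-2-ynoic acid; 8 potassium methyl malonate
Product: 10 methyl 3-oxo-5-Ar-pent-4-ynoate (Ar–C≡C–CO–CH2–CO2Me), via acyl imidazolide 9 (not isolated)
Conditions: CDI, THF, rt; then 8, MgCl2, Et3N (premixed in MeCN), rt to 40 °C; cold 1 M HCl
Reagents that add atoms: none
Why: In this Masamune–Brooks homologation the acyl imidazolide C-acylates the magnesium enolate of the malonate half ester and the acylmalonate loses CO2, while the magnesium chelate of the product shields the ynone from conjugate addition of imidazole.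

Step 5
Reactants: 10 methyl 3-oxo-5-Ar-pent-4-ynoate; 11 methyl propiolate
Product: 13 methyl 6-oxo-2-(Ar-ethynyl)-6H-pyran-3-carboxylate, via acylglutaconate 12 (not isolated)
Conditions: DABCO (0.1 equiv), CH2Cl2, 0 °C to rt; then toluene, DBU (0.2 equiv), 5 Å molecular sieves, 80 °C
Reagents that add atoms: none
Why: Amine-catalysed Michael addition of the β-keto ester carbon to the propiolate gives the 2-acylglutaconate, whose enol oxygen lactonises onto the remote ester once DBU equilibrates the alkene geometry and the sieves take up methanol, a known Michael addition–lactonisation route from 1,3-dicarbonyl compounds to 2-pyrones that places the ester on pyrone C5 and the alkyne on C6 (2-pyrone numbering).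

Step 6
Reactants: 14 4-hydroxybenzaldehyde
Product: 15 4-[(triisopropylsilyl)oxy]benzaldehyde (Ar–CHO)
Conditions: i-Pr3SiCl, imidazole, DMF, rt
Reagents that add atoms: triisopropylsilyl chloride, CC(C)[Si](Cl)(C(C)C)C(C)C
Why: Imidazole-promoted O-silylation of the phenol leaves the aldehyde untouched and gives the electrophile for the benzhydrol with the same protecting group as the rest of the route.

Step 7
Reactants: 2 (4-iodophenoxy)triisopropylsilane; 15 4-[(triisopropylsilyl)oxy]benzaldehyde
Product: 17 bis-Ar-methanol (Ar2CHOH), via aryl Grignard reagent 16 (not isolated)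
Conditions: 2, Mg, THF, rt; then 15 (0.95 equiv), 0 °C to rt; aq NH4Cl
Reagents that add atoms: none
Why: Addition of an aryl Grignard reagent to an aromatic aldehyde is the standard synthesis of diarylmethanols, the aryl iodide inserts magnesium readily, and the hindered aryl silyl ethers are inert to the organomagnesium reagent at or below rt.

Step 8
Reactants: 17 bis-Ar-methanol; 5 (4-ethynylphenoxy)triisopropylsilane
Product: 20 1,1,3-tris-Ar-prop-2-yne (Ar2CH–C≡C–Ar), via diarylmethyl chloride 18 (not isolated), via alkynylmagnesium bromide 19 (not isolated)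
Conditions: 17, SOCl2, CH2Cl2, 0 °C, evaporate; 5, EtMgBr, THF, 40 °C; combine (chloride 1.1 equiv), CuBr·SMe2 (5 mol %), THF, −20 °C to rt
Reagents that add atoms: none
Why: The diarylmethyl chloride, stabilised by two para silyloxy groups, ionises readily and is captured at carbon by the alkynyl Grignard reagent (copper-assisted SN1-type alkynylation of a benzhydryl halide, as in the classical preparation of 3,3-diarylpropynes), and the slight excess of chloride keeps the acidic propargylic C–H of the product from being deprotonated.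

Step 9
Reactants: 13 methyl 6-oxo-2-(Ar-ethynyl)-6H-pyran-3-carboxylate; 20 1,1,3-tris-Ar-prop-2-yne
Product: 22 methyl 3-(Ar2CH)-4-Ar-2-(Ar-ethynyl)benzoate, via bridged lactone 21 (not isolated)
Conditions: 20 (2.5 equiv), BHT (5 mol %), 1,2-dichlorobenzene (1 M in 13), sealed tube, 180 °C
Reagents that add atoms: none
Why: The electron-poor pyrone 13 is the diene (pyrone C3 to C6) and the aryl-polarised alkyne 20 the dienophile in an asynchronous inverse-demand Diels–Alder reaction: the alkyne carbon remote from Ar, the nucleophilic terminus carrying the diarylmethyl group, bonds to pyrone C6, the electrophilic position activated by both the lactone carbonyl and the C5 ester, while the aryl-bearing carbon bonds to C3. The bridged lactone 21 then loses CO2 by retro-[4+2] at the reaction temperature, which makes the sequence irreversible. The closest known reaction is the thermal cycloaddition–decarboxylation of coumalate esters with aryl alkynes, which places the aryl group para to the ester, exactly the relation of C2 to C5 in ring A. Ring A is closed by intermolecular [4+2] cycloaddition (bonds C1–C6 and C2–C3) and aromatised by the cycloreversion, and the two bridgehead stereocentres of 21 disappear with the CO2, so nothing stereochemical has to be controlled. The step needs regioselectivity, which the donor aryl group on the alkyne and the slim linear alkynyl substituent at pyrone C6 should secure, and chemoselectivity over the diarylalkynes of 13 and 22, which the excess of 20 and the lower nucleophilicity of an alkyne conjugated to the pyrone or flanked by two ortho substituents should secure.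

Step 10
Reactants: 22 methyl 3-(Ar2CH)-4-Ar-2-(Ar-ethynyl)benzoate
Product: 23 [3-(Ar2CH)-4-Ar-2-(Ar-ethynyl)phenyl]methanol
Conditions: i-Bu2AlH (3 equiv), CH2Cl2, −78 °C to 0 °C; aq KNaC4H4O6
Reagents that add atoms: none
Why: Hydride reduction of the methyl benzoate with i-Bu2AlH gives the benzylic alcohol, while diaryl alkynes, aryl silyl ethers and the triarylmethane are inert below 0 °C.

Step 11
Reactants: 23 [3-(Ar2CH)-4-Ar-2-(Ar-ethynyl)phenyl]methanol
Product: 24 4,4'-({3-(hydroxymethyl)-6-(4-hydroxyphenyl)-2-[(4-hydroxyphenyl)ethynyl]phenyl}methylene)diphenol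
Conditions: Bu4NF (4.4 equiv), AcOH (4.4 equiv), THF, 0 °C, argon
Reagents that add atoms: none
Why: Fluoride-mediated desilylation cleaves the four aryl O–Si bonds, and the acetic acid buffer keeps phenoxide and benzylic alkoxide concentrations low so that no oxygen nucleophile adds to the neighbouring alkyne.

Step 12
Reactants: 24 4,4'-({3-(hydroxymethyl)-6-(4-hydroxyphenyl)-2-[(4-hydroxyphenyl)ethynyl]phenyl}methylene)diphenol
Product: 25 selaginellin
Conditions: DDQ (1.0 equiv), 1,4-dioxane, rt
Reagents that add atoms: none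
Why: DDQ abstracts hydride from the methine flanked by two 4-hydroxyphenyl groups and the resulting cation loses a phenolic proton to give the quinone methide (the classical dehydrogenation of leuco triarylmethanes to fuchsones), the other two phenols having no para benzylic hydrogen and the CH2OH on ring A being far less hydridic.

**Compound list**
1 | 4-iodophenol | Oc1ccc(I)cc1 | starting material
2 | (4-iodophenoxy)triisopropylsilane | Ic1ccc(O[Si](C(C)C)(C(C)C)C(C)C)cc1 | intermediate
3 | ethynyltrimethylsilane | C#C[Si](C)(C)C | starting material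
4 | triisopropyl{4-[(trimethylsilyl)ethynyl]phenoxy}silane (not isolated) | C[Si](C)(C)C#Cc1ccc(O[Si](C(C)C)(C(C)C)C(C)C)cc1 | intermediate
5 | (4-ethynylphenoxy)triisopropylsilane | C#Cc1ccc(O[Si](C(C)C)(C(C)C)C(C)C)cc1 | intermediate
6 | ({4-[(triisopropylsilyl)oxy]phenyl}ethynyl)lithium (not isolated) | [Li]C#Cc1ccc(O[Si](C(C)C)(C(C)C)C(C)C)cc1 | intermediate
7 | 3-{4-[(triisopropylsilyl)oxy]phenyl}prop-2-ynoic acid | OC(=O)C#Cc1ccc(O[Si](C(C)C)(C(C)C)C(C)C)cc1 | intermediate
8 | potassium 3-methoxy-3-oxopropanoate (potassium methyl malonate) | [K+].[O-]C(=O)CC(=O)OC | starting material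
9 | 1-(1H-imidazol-1-yl)-3-{4-[(triisopropylsilyl)oxy]phenyl}prop-2-yn-1-one (not isolated) | O=C(C#Cc1ccc(O[Si](C(C)C)(C(C)C)C(C)C)cc1)n1ccnc1 | intermediate
10 | methyl 3-oxo-5-{4-[(triisopropylsilyl)oxy]phenyl}pent-4-ynoate | COC(=O)CC(=O)C#Cc1ccc(O[Si](C(C)C)(C(C)C)C(C)C)cc1 | intermediate
11 | methyl propiolate | C#CC(=O)OC | starting material
12 | dimethyl (2E)-4-(3-{4-[(triisopropylsilyl)oxy]phenyl}prop-2-ynoyl)pent-2-enedioate (not isolated; C4 racemic and enolisable) | COC(=O)/C=C/C(C(=O)OC)C(=O)C#Cc1ccc(O[Si](C(C)C)(C(C)C)C(C)C)cc1 | intermediate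
13 | methyl 6-oxo-2-({4-[(triisopropylsilyl)oxy]phenyl}ethynyl)-6H-pyran-3-carboxylate (the 6-alkynyl 2-pyrone-5-carboxylate in coumalate numbering) | COC(=O)C1=C(C#Cc2ccc(O[Si](C(C)C)(C(C)C)C(C)C)cc2)OC(=O)C=C1 | intermediate
14 | 4-hydroxybenzaldehyde | O=Cc1ccc(O)cc1 | starting material
15 | 4-[(triisopropylsilyl)oxy]benzaldehyde | O=Cc1ccc(O[Si](C(C)C)(C(C)C)C(C)C)cc1 | intermediate
16 | iodo{4-[(triisopropylsilyl)oxy]phenyl}magnesium (not isolated) | I[Mg]c1ccc(O[Si](C(C)C)(C(C)C)C(C)C)cc1 | intermediate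
17 | bis{4-[(triisopropylsilyl)oxy]phenyl}methanol | OC(c1ccc(O[Si](C(C)C)(C(C)C)C(C)C)cc1)c1ccc(O[Si](C(C)C)(C(C)C)C(C)C)cc1 | intermediate
18 | chlorobis{4-[(triisopropylsilyl)oxy]phenyl}methane (not isolated) | ClC(c1ccc(O[Si](C(C)C)(C(C)C)C(C)C)cc1)c1ccc(O[Si](C(C)C)(C(C)C)C(C)C)cc1 | intermediate
19 | bromo({4-[(triisopropylsilyl)oxy]phenyl}ethynyl)magnesium (not isolated) | Br[Mg]C#Cc1ccc(O[Si](C(C)C)(C(C)C)C(C)C)cc1 | intermediate
20 | 1,1,3-tris{4-[(triisopropylsilyl)oxy]phenyl}prop-2-yne | c1cc(O[Si](C(C)C)(C(C)C)C(C)C)ccc1C#CC(c1ccc(O[Si](C(C)C)(C(C)C)C(C)C)cc1)c1ccc(O[Si](C(C)C)(C(C)C)C(C)C)cc1 | intermediate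
21 | methyl 7-(bis{4-[(triisopropylsilyl)oxy]phenyl}methyl)-3-oxo-8-{4-[(triisopropylsilyl)oxy]phenyl}-1-({4-[(triisopropylsilyl)oxy]phenyl}ethynyl)-2-oxabicyclo[2.2.2]octa-5,7-diene-6-carboxylate (not isolated; racemic, one enantiomer drawn) | COC(=O)C1=C[C@H]2C(=O)O[C@]1(C#Cc3ccc(O[Si](C(C)C)(C(C)C)C(C)C)cc3)C(C(c3ccc(O[Si](C(C)C)(C(C)C)C(C)C)cc3)c3ccc(O[Si](C(C)C)(C(C)C)C(C)C)cc3)=C2c3ccc(O[Si](C(C)C)(C(C)C)C(C)C)cc3 | intermediate
22 | methyl 3-(bis{4-[(triisopropylsilyl)oxy]phenyl}methyl)-4-{4-[(triisopropylsilyl)oxy]phenyl}-2-({4-[(triisopropylsilyl)oxy]phenyl}ethynyl)benzoate | COC(=O)c1ccc(-c2ccc(O[Si](C(C)C)(C(C)C)C(C)C)cc2)c(C(c2ccc(O[Si](C(C)C)(C(C)C)C(C)C)cc2)c2ccc(O[Si](C(C)C)(C(C)C)C(C)C)cc2)c1C#Cc1ccc(O[Si](C(C)C)(C(C)C)C(C)C)cc1 | intermediate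
23 | [3-(bis{4-[(triisopropylsilyl)oxy]phenyl}methyl)-4-{4-[(triisopropylsilyl)oxy]phenyl}-2-({4-[(triisopropylsilyl)oxy]phenyl}ethynyl)phenyl]methanol | OCc1ccc(-c2ccc(O[Si](C(C)C)(C(C)C)C(C)C)cc2)c(C(c2ccc(O[Si](C(C)C)(C(C)C)C(C)C)cc2)c2ccc(O[Si](C(C)C)(C(C)C)C(C)C)cc2)c1C#Cc1ccc(O[Si](C(C)C)(C(C)C)C(C)C)cc1 | intermediate
24 | 4,4'-({3-(hydroxymethyl)-6-(4-hydroxyphenyl)-2-[(4-hydroxyphenyl)ethynyl]phenyl}methylene)diphenol | OCc1ccc(-c2ccc(O)cc2)c(C(c2ccc(O)cc2)c2ccc(O)cc2)c1C#Cc1ccc(O)cc1 | intermediate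
25 | selaginellin, 4-[{3-(hydroxymethyl)-6-(4-hydroxyphenyl)-2-[(4-hydroxyphenyl)ethynyl]phenyl}(4-hydroxyphenyl)methylidene]cyclohexa-2,5-dien-1-one | O=C1C=CC(=C(c2ccc(O)cc2)c2c(-c3ccc(O)cc3)ccc(CO)c2C#Cc2ccc(O)cc2)C=C1 | target

**Count**
Total steps: 12. Longest linear sequence: 9 steps (1, 2, 3, 4, 5, 9, 10, 11, 12).

**Steps most likely to fail**

1. Step 9. The cycloaddition may be too slow at the crowded C1–C6 bond, so that thermal self-cycloaddition or oligomerisation of the pyrone takes over, or regiocontrol may erode. The fallback keeps the cycloaddition but shrinks the C1 substituent; it sets out from 13 and 19 and comes back to the route at 22. Alkynylmagnesium bromide 19 and triethyl orthoformate (Bodroux–Chichibabin-type reaction) should give [4-(3,3-diethoxyprop-1-yn-1-yl)phenoxy]triisopropylsilane F1. Heating F1 with 13 as in step 9 should pass through the bridged lactone methyl 7-(diethoxymethyl)-3-oxo-8-Ar-1-(Ar-ethynyl)-2-oxabicyclo[2.2.2]octa-5,7-diene-6-carboxylate F2 and, after loss of CO2, give methyl 3-(diethoxymethyl)-4-Ar-2-(Ar-ethynyl)benzoate F3. Pyridinium tosylate in wet acetone should free methyl 3-formyl-4-Ar-2-(Ar-ethynyl)benzoate F4. Aryl Grignard reagent 16 (1 equiv, THF, −78 °C) should add to the aldehyde only and give methyl 3-[hydroxy(Ar)methyl]-4-Ar-2-(Ar-ethynyl)benzoate F5. Friedel–Crafts alkylation of phenol with this carbinol (phenol in large excess so that intermolecular capture outruns attack by the neighbouring alkyne, FeCl3 cat., CH2Cl2) should give methyl 3-[(4-hydroxyphenyl)(Ar)methyl]-4-Ar-2-(Ar-ethynyl)benzoate F6. Silylation of F6 (i-Pr3SiCl, imidazole) gives 22.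

2. Step 5. The alkynyl β-keto ester may self-condense by conjugate addition to its own ynone, or be O-vinylated, before the propiolate is engaged. The fallback makes the same acylglutaconate by C-acylation and avoids 10; it sets out from 7 and comes back at 12 and hence 13. Oxalyl chloride with catalytic DMF should give 3-Ar-prop-2-ynoyl chloride F7. The sodium dienolate of commercial dimethyl glutaconate (NaH, 2 equiv, THF, 0 °C) should be C-acylated by F7 at C2 to give 12, which is lactonised with DBU and molecular sieves as in step 5.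

3. Step 8. Electron transfer between the alkynyl Grignard reagent and the easily ionised chloride may cause reductive dimerisation, or the product may be deprotonated and isomerise to the allene. The fallback replaces the substitution by carbonyl addition and ionic hydrogenation; it sets out from 17 and 6 and comes back at 20. MnO2 (CH2Cl2, rt) should oxidise 17 to bis{4-[(triisopropylsilyl)oxy]phenyl}methanone F8. Lithium acetylide 6 should add to F8 to give 1,1,3-tris{4-[(triisopropylsilyl)oxy]phenyl}prop-2-yn-1-ol F9. Et3SiH with CF3CO2H (CH2Cl2, −40 °C) should reduce the propargylic cation at the diaryl-substituted carbon to give 20.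

Further compounds
F1 | step 9 | [4-(3,3-diethoxyprop-1-yn-1-yl)phenoxy]triisopropylsilane | CCOC(OCC)C#Cc1ccc(O[Si](C(C)C)(C(C)C)C(C)C)cc1
F2 | step 9 | methyl 7-(diethoxymethyl)-3-oxo-8-{4-[(triisopropylsilyl)oxy]phenyl}-1-({4-[(triisopropylsilyl)oxy]phenyl}ethynyl)-2-oxabicyclo[2.2.2]octa-5,7-diene-6-carboxylate (racemic, one enantiomer drawn; not isolated) | COC(=O)C1=C[C@H]2C(=O)O[C@]1(C#Cc3ccc(O[Si](C(C)C)(C(C)C)C(C)C)cc3)C(C(OCC)OCC)=C2c3ccc(O[Si](C(C)C)(C(C)C)C(C)C)cc3
F3 | step 9 | methyl 3-(diethoxymethyl)-4-{4-[(triisopropylsilyl)oxy]phenyl}-2-({4-[(triisopropylsilyl)oxy]phenyl}ethynyl)benzoate | COC(=O)c1ccc(-c2ccc(O[Si](C(C)C)(C(C)C)C(C)C)cc2)c(C(OCC)OCC)c1C#Cc1ccc(O[Si](C(C)C)(C(C)C)C(C)C)cc1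
F4 | step 9 | methyl 3-formyl-4-{4-[(triisopropylsilyl)oxy]phenyl}-2-({4-[(triisopropylsilyl)oxy]phenyl}ethynyl)benzoate | COC(=O)c1ccc(-c2ccc(O[Si](C(C)C)(C(C)C)C(C)C)cc2)c(C=O)c1C#Cc1ccc(O[Si](C(C)C)(C(C)C)C(C)C)cc1
F5 | step 9 | methyl 3-(hydroxy{4-[(triisopropylsilyl)oxy]phenyl}methyl)-4-{4-[(triisopropylsilyl)oxy]phenyl}-2-({4-[(triisopropylsilyl)oxy]phenyl}ethynyl)benzoate (racemic) | COC(=O)c1ccc(-c2ccc(O[Si](C(C)C)(C(C)C)C(C)C)cc2)c(C(O)c2ccc(O[Si](C(C)C)(C(C)C)C(C)C)cc2)c1C#Cc1ccc(O[Si](C(C)C)(C(C)C)C(C)C)cc1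
F6 | step 9 | methyl 3-[(4-hydroxyphenyl){4-[(triisopropylsilyl)oxy]phenyl}methyl]-4-{4-[(triisopropylsilyl)oxy]phenyl}-2-({4-[(triisopropylsilyl)oxy]phenyl}ethynyl)benzoate (racemic) | COC(=O)c1ccc(-c2ccc(O[Si](C(C)C)(C(C)C)C(C)C)cc2)c(C(c2ccc(O)cc2)c2ccc(O[Si](C(C)C)(C(C)C)C(C)C)cc2)c1C#Cc1ccc(O[Si](C(C)C)(C(C)C)C(C)C)cc1
F7 | step 5 | 3-{4-[(triisopropylsilyl)oxy]phenyl}prop-2-ynoyl chloride | O=C(Cl)C#Cc1ccc(O[Si](C(C)C)(C(C)C)C(C)C)cc1
F8 | step 8 | bis{4-[(triisopropylsilyl)oxy]phenyl}methanone | O=C(c1ccc(O[Si](C(C)C)(C(C)C)C(C)C)cc1)c1ccc(O[Si](C(C)C)(C(C)C)C(C)C)cc1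
F9 | step 8 | 1,1,3-tris{4-[(triisopropylsilyl)oxy]phenyl}prop-2-yn-1-ol | OC(C#Cc1ccc(O[Si](C(C)C)(C(C)C)C(C)C)cc1)(c1ccc(O[Si](C(C)C)(C(C)C)C(C)C)cc1)c1ccc(O[Si](C(C)C)(C(C)C)C(C)C)cc1
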